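All runs were generated by integration with made-up constants; noise was put on by code.

How much J and how much E stand in the flask after 1.0 h, and is it still moving by then?

common to all: X 100 mM (held)
- gamma: E 0.67 M; G 0.2 mol%; run made earlier
- eta: E 1.5 M; G 0.2 mol%; run made earlier
- beta: E 1 M; G 0.4 mol%; run made earlier
- flask: E 1.0 M; G 0.2 mol%; time 1.0 h

- gamma (time / min: J / %, E / %): 2.50: 16, 89; 8.00: 33, 69; 15.0: 46, 52; 20.0: 51, 45; 30.0: 57, 43; 40.0: 61, 42; 50.0: 57, 42
- eta (time / min: J / %, E / %): 6.00: 41, 59; 15.0: 55, 46; 20.0: 59, 44; 30.0: 62, 43; 40.0: 61, 39; 50.0: 61, 42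
- beta (time / min: J / %, E / %): 4.00: 42, 60; 12.0: 59, 44; 20.0: 60, 44; 30.0: 59, 40; 50.0: 59, 40

(readings scatter by 2 percentage points)

- at the start none of X is in solution

- J present at 1.0 h, in percent of the E charged
- E present at 1.0 h, in percent of the E charged

The three runs end near one composition: the last E readings average E∞ = 41.3%, and J, taken as the rest, is 58.7%. The open matter is speed. The first reading of the beta run gives the approach constant k, the fall per minute in the logarithm of E's distance from E∞, a pseudo-first-order constant:

k(beta) = ln(distance at start / distance at reading) / time = 0.286 min⁻¹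

One objection is that k may follow the loading of G rather than its concentration. The gamma and eta runs share a loading, yet the second reading of the gamma run, where E has fallen by 31 percentage points, and the first reading of the eta run give 0.0940 min⁻¹ and 0.200 min⁻¹, about twice apart, and their concentrations of G also stand about twice apart. So this reckoning scales k by [G], 2.00 mM in the flask against 4.00 mM in the beta run:

k(flask) = 0.143 min⁻¹

A second objection is that E∞ assumed the runs had finished. Putting k back in, the gamma run has k = 0.0959 min⁻¹, which leaves a distance of 0.485% at its last reading, less than the scatter. E∞ therefore stands. The flask's distance at 1.0 h is 0.0109%, so this reckoning gives E 41.3% and J 58.7%.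

The forecast gives J 60% and E 41%, its J lying 1.3 points above this reckoning: “it looks like a true equilibrium at fixed X”.

The flask gives J 58.3% and E 41.6%.

    X ⇌ Q, rate k1*(csat - [Q]) (kL = 9.38 min⁻¹)
    E + Q + G ⇌ G + J (K = 14.0 L mol⁻¹, k = 497 L² mol⁻² min⁻¹)
    J → L (k = 3.01 × 10⁻⁵ min⁻¹)

In the flask, half of the turnover of E with Q, the dissolved X, was done by 4.54 min, against a half-time of 4.85 min from k. E has moved by 5 points at a loading of 0.049 mol%. With G at 0.05 mol%, k becomes 0.0358 min⁻¹, which puts E at 48.2% after 1.0 h; that neighbouring flask held E 46.4%.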